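The plan cuts the aryl ketone bond C4–C4a of the pyranone ring C. Carbon C4a of ring A lies ortho to the ether oxygen O1 and para to the oxygen on C7. It is therefore the most nucleophilic carbon within reach of an acyl electrophile at C4. One intramolecular Friedel–Crafts acylation at −78 °C forms C4–C4a, closes the six-membered ring C and carries the labile C3 stereocentre through untouched. Its precursor is the open-chain (S)-2-(chromen-6-yl)-3-(3-silyloxyphenoxy)propanoic acid. The stereocentre is set early, by lipase monoacetylation of a prochiral 2-aryl-1,3-propanediol in which that carbon bears no acidic hydrogen. It becomes acidic only in the last three steps.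

Key step: step 9

Notation: ring A is the benzo ring and ring C the pyranone ring of the chromanone, ring B is the benzene ring on C3, and ring D is the dimethylpyran ring fused to ring B; C2, C3, C4, C4a and C7 are chromanone positions.

Assumption: the lipase is taken to acetylate the pro-S hydroxymethyl arm of the prochiral diol; the sense and level of this selection must be confirmed on the monoacetate before material is carried on.

Step 1
Reactants: 1 4-bromo-3-methoxyphenol; 2 3-methylbut-2-enal
Product: 4 6-bromo-7-methoxy-2,2-dimethyl-2H-chromene, via ortho-quinone methide 3 (not isolated)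
Conditions: PhB(OH)2 (1.0 equiv), AcOH, toluene, reflux, Dean–Stark trap
Reagents that add atoms: none
Why: Boronic-acid-templated condensation of a phenol with an enal should deliver ortho-quinone methide 3, which closes ring D by oxa-6π electrocyclisation; the C–C bond forms at the open ortho carbon para to the methoxy group rather than at the crowded carbon between the two oxygens, and since bromine is already in place no electrophilic bromination, which would go for the ring D olefin, is needed.

Step 2
Reactants: 4 6-bromo-7-methoxy-2,2-dimethyl-2H-chromene; 5 diethyl malonate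
Product: 6 diethyl 2-(7-methoxy-2,2-dimethyl-2H-chromen-6-yl)malonate
Conditions: Pd2(dba)3 (2 mol %), P(t-Bu)3·HBF4 (8 mol %), K3PO4 (3 equiv), toluene, 80 °C
Reagents that add atoms: none
Why: Palladium-catalysed α-arylation of a malonate (Buchwald–Hartwig type): the bulky, electron-rich phosphine allows oxidative addition of zerovalent palladium into the electron-rich, ortho-substituted C–Br bond, and the product rests as its potassium enolate, which prevents a second arylation.

Step 3
Reactants: 6 diethyl 2-(7-methoxy-2,2-dimethyl-2H-chromen-6-yl)malonate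
Product: 7 2-(7-methoxy-2,2-dimethyl-2H-chromen-6-yl)propane-1,3-diol
Conditions: LiAlH4 (2.5 equiv), THF, 0 °C to rt, slow addition of 6 to the hydride; then H2O
Reagents that add atoms: none
Why: Hydride reduction of both esters; adding 6 slowly to excess LiAlH4 lets reduction outrun deprotonation of the malonate C–H, the unactivated ring D olefin is inert to hydride, and the diol formed is prochiral with no acidic hydrogen at the future C3.

Step 4
Reactants: 7 2-(7-methoxy-2,2-dimethyl-2H-chromen-6-yl)propane-1,3-diol
Product: 8 (2S)-3-hydroxy-2-(7-methoxy-2,2-dimethyl-2H-chromen-6-yl)propyl acetate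
Conditions: Burkholderia cepacia lipase (Amano PS), vinyl acetate (5 equiv), t-BuOMe, 25 °C; filter, concentrate, use promptly
Reagents that add atoms: vinyl acetate, C=COC(C)=O
Why: Lipase-catalysed irreversible transesterification (desymmetrisation by selection between enantiotopic groups): the chiral acyl-enzyme tells the two CH2OH arms apart, acetylation of the pro-S arm sets the stereocentre as S, tautomerisation of the released vinyl alcohol to acetaldehyde makes the transfer irreversible, and slight over-acetylation should remove the minor enantiomer as the achiral diacetate.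

Step 5
Reactants: 9 resorcinol
Product: 10 3-(triisopropylsilyloxy)phenol
Conditions: TIPSCl (1 equiv), imidazole, resorcinol (3 equiv), DMF, 0 °C to rt
Reagents that add atoms: triisopropylsilyl chloride (TIPSCl), CC(C)[Si](Cl)(C(C)C)C(C)C
Why: Statistical monosilylation by the silyl chloride/imidazole protocol with the diol in excess; surplus resorcinol washes out with water, and the bulky silyl group is chosen because it later screens the ring carbon between the two oxygens and comes off without base.

Step 6
Reactants: 8 (2S)-3-hydroxy-2-(7-methoxy-2,2-dimethyl-2H-chromen-6-yl)propyl acetate; 10 3-(triisopropylsilyloxy)phenol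
Product: 11 (2S)-2-(7-methoxy-2,2-dimethyl-2H-chromen-6-yl)-3-[3-(triisopropylsilyloxy)phenoxy]propyl acetate
Conditions: PPh3, DIAD (added last, dropwise), THF, 0 °C to rt
Reagents that add atoms: none
Why: Mitsunobu etherification: the phenoxide displaces the alkoxyphosphonium group at the primary CH2 by SN2, so the neighbouring stereocentre is not touched, and the nearly neutral medium avoids the acetyl migration between the two oxygens that would interconvert the enantiomers of 8.

Step 7
Reactants: 11 (2S)-2-(7-methoxy-2,2-dimethyl-2H-chromen-6-yl)-3-[3-(triisopropylsilyloxy)phenoxy]propyl acetate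
Product: 12 (2R)-2-(7-methoxy-2,2-dimethyl-2H-chromen-6-yl)-3-[3-(triisopropylsilyloxy)phenoxy]propan-1-ol
Conditions: i-Bu2AlH (2.5 equiv), CH2Cl2, −78 °C; aq. potassium sodium tartrate
Reagents that add atoms: none
Why: Reductive cleavage of the acetate with an aluminium hydride avoids the basic methanolysis that endangers an aryl silyl ether; the stereocentre still has no acidic hydrogen, and the descriptor changes from S to R only because the priority order of the two arms changes.

Step 8
Reactants: 12 (2R)-2-(7-methoxy-2,2-dimethyl-2H-chromen-6-yl)-3-[3-(triisopropylsilyloxy)phenoxy]propan-1-ol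
Product: 14 (2S)-2-(7-methoxy-2,2-dimethyl-2H-chromen-6-yl)-3-[3-(triisopropylsilyloxy)phenoxy]propanoic acid, via aldehyde 13 (not isolated)
Conditions: TEMPO (2,2,6,6-tetramethylpiperidin-1-oxyl, 20 mol %), PhI(OAc)2 (2.2 equiv), MeCN/H2O with CH2Cl2 as cosolvent, 0 °C to rt
Reagents that add atoms: water, O
Why: Oxoammonium-catalysed oxidation (TEMPO/PhI(OAc)2) takes the primary alcohol through aldehyde 13 and its hydrate to the acid in one pot in a weakly acidic, base-free and chlorine-free medium, so the aldehyde should have little time to enolise or to expel the aryloxide, and the electron-rich rings and the ring D olefin are not halogenated.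

Step 9
Reactants: 14 (2S)-2-(7-methoxy-2,2-dimethyl-2H-chromen-6-yl)-3-[3-(triisopropylsilyloxy)phenoxy]propanoic acid
Product: 16 (3S)-3-(7-methoxy-2,2-dimethyl-2H-chromen-6-yl)-7-(triisopropylsilyloxy)chroman-4-one, via acid chloride 15 (not isolated)
Conditions: Me2C=C(Cl)NMe2 (1.0 equiv, run to full consumption), CH2Cl2, 0 °C; dilute to 0.01 M, 2,6-di-tert-butyl-4-methylpyridine (1.2 equiv), SnCl4 (2.5 equiv), −78 °C; quench cold into pH 7 phosphate buffer
Reagents that add atoms: 1-chloro-N,N,2-trimethylprop-1-en-1-amine, CC(C)=C(Cl)N(C)C (supplies the chlorine of 15; no reagent atom stays in 16)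
Why: The α-chloroenamine turns acid 14 into acid chloride 15 without setting free HCl, SnCl4 then polarises the C–Cl bond to an acylium-like complex, the ring A carbon ortho to the ether oxygen and para to the silyloxy group attacks it, and loss of a proton from the arenium ion restores the aromatic ring. The closest known reaction type is the intramolecular Friedel–Crafts acylation of 3-aryloxypropanoic acids to chroman-4-ones. Ring C closes as a six-membered ring by electrophilic aromatic substitution, exo with respect to the acyl C=O, and C4–C4a is the only skeletal bond formed. No stereocentre is created; the S configuration at C3 is merely carried through, which should hold because attack by the doubly activated carbon at −78 °C is faster than ketene or enol formation and because the only base present is a pyridine too hindered to reach the acyl group or tin. The step needs regioselectivity between the two carbons ortho to the ether oxygen, secured by the bulky silyl group that screens the carbon between the two oxygens, and chemoselectivity against ring B and the ring D olefin, secured by geometry (closure onto ring B would give a four-membered ring) and by high dilution. HCl-free activation, exactly one equivalent of chloroenamine (an excess would give a keteniminium ion with tin) and the proton trap should keep the acid-sensitive ring D olefin intact, and the low temperature holds back loss of CO from the acyl complex.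

Step 10
Reactants: 16 (3S)-3-(7-methoxy-2,2-dimethyl-2H-chromen-6-yl)-7-(triisopropylsilyloxy)chroman-4-one
Product: 17 (3S)-7-hydroxy-3-(7-methoxy-2,2-dimethyl-2H-chromen-6-yl)chroman-4-one (CNP0226344.1)
Conditions: HF·pyridine, extra pyridine, THF, 0 °C, polyethylene vessel; pH 7 buffer work-up, no basic wash
Reagents that add atoms: none
Why: Fluoride-driven cleavage of the aryl silyl ether, powered by the strong Si–F bond, in a buffered weakly acidic medium that holds no base strong enough to remove the C3 hydrogen and is not acidic enough to protonate the ring D olefin.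

Compound list
1 | 4-bromo-3-methoxyphenol | COc1cc(O)ccc1Br | starting material
2 | 3-methylbut-2-enal | CC(C)=CC=O | starting material
3 | 4-bromo-3-methoxy-6-(3-methylbut-2-en-1-ylidene)cyclohexa-2,4-dien-1-one (ortho-quinone methide) | O=C1C=C(OC)C(Br)=CC1=CC=C(C)C | intermediate
4 | 6-bromo-7-methoxy-2,2-dimethyl-2H-chromene | COc1cc2OC(C)(C)C=Cc2cc1Br | intermediate
5 | diethyl malonate | CCOC(=O)CC(=O)OCC | starting material
6 | diethyl 2-(7-methoxy-2,2-dimethyl-2H-chromen-6-yl)malonate | CCOC(=O)C(C(=O)OCC)c1cc2C=CC(C)(C)Oc2cc1OC | intermediate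
7 | 2-(7-methoxy-2,2-dimethyl-2H-chromen-6-yl)propane-1,3-diol | OCC(CO)c1cc2C=CC(C)(C)Oc2cc1OC | intermediate
8 | (2S)-3-hydroxy-2-(7-methoxy-2,2-dimethyl-2H-chromen-6-yl)propyl acetate | CC(=O)OC[C@@H](c1cc2C=CC(C)(C)Oc2cc1OC)CO | intermediate
9 | resorcinol | Oc1cccc(O)c1 | starting material
10 | 3-(triisopropylsilyloxy)phenol | Oc1cccc(O[Si](C(C)C)(C(C)C)C(C)C)c1 | intermediate
11 | (2S)-2-(7-methoxy-2,2-dimethyl-2H-chromen-6-yl)-3-[3-(triisopropylsilyloxy)phenoxy]propyl acetate | CC(=O)OC[C@@H](c1cc2C=CC(C)(C)Oc2cc1OC)COc1cccc(O[Si](C(C)C)(C(C)C)C(C)C)c1 | intermediate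
12 | (2R)-2-(7-methoxy-2,2-dimethyl-2H-chromen-6-yl)-3-[3-(triisopropylsilyloxy)phenoxy]propan-1-ol | OC[C@@H](c1cc2C=CC(C)(C)Oc2cc1OC)COc1cccc(O[Si](C(C)C)(C(C)C)C(C)C)c1 | intermediate
13 | (2S)-2-(7-methoxy-2,2-dimethyl-2H-chromen-6-yl)-3-[3-(triisopropylsilyloxy)phenoxy]propanal | O=C[C@@H](c1cc2C=CC(C)(C)Oc2cc1OC)COc1cccc(O[Si](C(C)C)(C(C)C)C(C)C)c1 | intermediate
14 | (2S)-2-(7-methoxy-2,2-dimethyl-2H-chromen-6-yl)-3-[3-(triisopropylsilyloxy)phenoxy]propanoic acid | OC(=O)[C@@H](c1cc2C=CC(C)(C)Oc2cc1OC)COc1cccc(O[Si](C(C)C)(C(C)C)C(C)C)c1 | intermediate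
15 | (2S)-2-(7-methoxy-2,2-dimethyl-2H-chromen-6-yl)-3-[3-(triisopropylsilyloxy)phenoxy]propanoyl chloride | ClC(=O)[C@@H](c1cc2C=CC(C)(C)Oc2cc1OC)COc1cccc(O[Si](C(C)C)(C(C)C)C(C)C)c1 | intermediate
16 | (3S)-3-(7-methoxy-2,2-dimethyl-2H-chromen-6-yl)-7-(triisopropylsilyloxy)chroman-4-one | O=C1c2ccc(O[Si](C(C)C)(C(C)C)C(C)C)cc2OC[C@@H]1c1cc2C=CC(C)(C)Oc2cc1OC | intermediate
17 | (3S)-7-hydroxy-3-(7-methoxy-2,2-dimethyl-2H-chromen-6-yl)chroman-4-one | COc1cc2c(cc1[C@H]1COc3cc(O)ccc3C1=O)C=CC(C)(C)O2 | target

Total step count: 10. Longest linear sequence: 9 (steps 1 to 4 and 6 to 10; step 5 is a one-step side branch).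

Steps most likely to fail

Step 9.
- **What may go wrong:** Tin or traces of protic acid may start cationic oligomerisation at the electron-rich ring D olefin. The activated acyl group may lose CO. The C3 configuration may erode through ketene or enol formation.
- **Fallback:** The same C4–C4a bond is made under neutral, reductive conditions from an aryl iodide and an aldehyde, not by electrophilic substitution. The fallback sets out from 8 and comes back at 16. Commercial 4-iodoresorcinol (Oc1ccc(I)c(O)c1) is silylated with TIPSCl and imidazole in DMF at the unhindered hydroxyl para to iodine, giving 2-iodo-5-(triisopropylsilyloxy)phenol F1. Mitsunobu coupling of F1 with 8 (PPh3, DIAD, THF) should give (2S)-3-[2-iodo-5-(triisopropylsilyloxy)phenoxy]-2-(7-methoxy-2,2-dimethyl-2H-chromen-6-yl)propyl acetate F2. Treatment with i-Bu2AlH at −78 °C frees (2R)-3-[2-iodo-5-(triisopropylsilyloxy)phenoxy]-2-(7-methoxy-2,2-dimethyl-2H-chromen-6-yl)propan-1-ol F3. Dess–Martin periodinane in CH2Cl2 gives (2S)-3-[2-iodo-5-(triisopropylsilyloxy)phenoxy]-2-(7-methoxy-2,2-dimethyl-2H-chromen-6-yl)propanal F4, which is used at once. An intramolecular Nozaki–Hiyama–Kishi reaction (CrCl2 in excess, catalytic NiCl2, DMF, rt) closes ring C to (3S)-3-(7-methoxy-2,2-dimethyl-2H-chromen-6-yl)-7-(triisopropylsilyloxy)chroman-4-ol F5 as a mixture of C4 epimers. A second Dess–Martin oxidation erases C4 as a stereocentre and gives 16.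

Step 4.
- **What may go wrong:** The acetyl group may go to the wrong arm, or the two arms may be poorly told apart, because the ortho-methoxy group and the bulky ring D fit the enzyme pocket badly. Acetyl migration between the two oxygens during isolation would add to the loss.
- **Fallback:** A small-molecule catalyst of selectable handedness replaces the enzyme. The fallback sets out from 7 and comes back at 12. Diol 7 is desymmetrised with vinyl benzoate in toluene at −15 °C. The dinuclear zinc catalyst is formed from Et2Zn and the ProPhenol ligand 2,6-bis{[2-(hydroxydiphenylmethyl)pyrrolidin-1-yl]methyl}-4-methylphenol, a known method for 2-aryl-1,3-propanediols. The ligand enantiomer that benzoylates the pro-S arm is used. This should give (2S)-3-hydroxy-2-(7-methoxy-2,2-dimethyl-2H-chromen-6-yl)propyl benzoate F6, whose acyl group also migrates less readily than acetyl. Mitsunobu coupling with 10 gives (2S)-2-(7-methoxy-2,2-dimethyl-2H-chromen-6-yl)-3-[3-(triisopropylsilyloxy)phenoxy]propyl benzoate F7. Treatment with i-Bu2AlH at −78 °C removes the benzoate and gives 12.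

Step 8.
- **What may go wrong:** The transient α-aryl aldehyde may enolise before it is oxidised further, which erodes the configuration of the acid.
- **Fallback:** The configuration is not preserved but re-established by a stereoconvergent step after ring closure. The fallback sets out from 16, made by step 9 from configurationally eroded 14, and comes back at 16. Noyori-type asymmetric transfer hydrogenation with dynamic kinetic resolution is a known reaction of isoflavanones. It is run with RuCl(p-cymene)[(S,S)-TsDPEN] and HCO2H/Et3N in EtOAc at rt. The amine equilibrates C3 while the catalyst reduces one enantiomer to the cis alcohol. This should give (3S,4S)-3-(7-methoxy-2,2-dimethyl-2H-chromen-6-yl)-7-(triisopropylsilyloxy)chroman-4-ol F8, with the ring D olefin left alone. Dess–Martin periodinane in CH2Cl2 at 0 °C then returns the ketone 16 under non-enolising conditions. The same repair serves if configuration is lost in step 9.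

Further compounds
F1 | step 9 | 2-iodo-5-(triisopropylsilyloxy)phenol | Oc1cc(O[Si](C(C)C)(C(C)C)C(C)C)ccc1I
F2 | step 9 | (2S)-3-[2-iodo-5-(triisopropylsilyloxy)phenoxy]-2-(7-methoxy-2,2-dimethyl-2H-chromen-6-yl)propyl acetate | CC(=O)OC[C@@H](c1cc2C=CC(C)(C)Oc2cc1OC)COc1cc(O[Si](C(C)C)(C(C)C)C(C)C)ccc1I
F3 | step 9 | (2R)-3-[2-iodo-5-(triisopropylsilyloxy)phenoxy]-2-(7-methoxy-2,2-dimethyl-2H-chromen-6-yl)propan-1-ol | OC[C@@H](c1cc2C=CC(C)(C)Oc2cc1OC)COc1cc(O[Si](C(C)C)(C(C)C)C(C)C)ccc1I
F4 | step 9 | (2S)-3-[2-iodo-5-(triisopropylsilyloxy)phenoxy]-2-(7-methoxy-2,2-dimethyl-2H-chromen-6-yl)propanal | O=C[C@@H](c1cc2C=CC(C)(C)Oc2cc1OC)COc1cc(O[Si](C(C)C)(C(C)C)C(C)C)ccc1I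
F5 | step 9 | (3S)-3-(7-methoxy-2,2-dimethyl-2H-chromen-6-yl)-7-(triisopropylsilyloxy)chroman-4-ol, mixture of C4 epimers | OC1c2ccc(O[Si](C(C)C)(C(C)C)C(C)C)cc2OC[C@@H]1c1cc2C=CC(C)(C)Oc2cc1OC
F6 | step 4 | (2S)-3-hydroxy-2-(7-methoxy-2,2-dimethyl-2H-chromen-6-yl)propyl benzoate | O=C(OC[C@@H](c1cc2C=CC(C)(C)Oc2cc1OC)CO)c1ccccc1
F7 | step 4 | (2S)-2-(7-methoxy-2,2-dimethyl-2H-chromen-6-yl)-3-[3-(triisopropylsilyloxy)phenoxy]propyl benzoate | O=C(OC[C@@H](c1cc2C=CC(C)(C)Oc2cc1OC)COc1cccc(O[Si](C(C)C)(C(C)C)C(C)C)c1)c1ccccc1
F8 | step 8 | (3S,4S)-3-(7-methoxy-2,2-dimethyl-2H-chromen-6-yl)-7-(triisopropylsilyloxy)chroman-4-ol | O[C@@H]1c2ccc(O[Si](C(C)C)(C(C)C)C(C)C)cc2OC[C@@H]1c1cc2C=CC(C)(C)Oc2cc1OC
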